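**Plan**
- The retrosynthesis first cuts the depside ester bond between the ring B carbonyl and O4 of ring A. This leaves two copies of one 2,4-dihydroxy-6-(2-oxoheptyl)benzoate unit, with the side-chain ketone masked as a dioxolane.
- Each arene is the dehydrogenated form of a 6-alkyl-2,4-dioxocyclohexane-1-carboxylate: C1 carries the ester, C2 and C4 the oxygens, and C6 is an sp3 CH. Ring bonds C1–C6 and C2–C3 are therefore cut back to dibenzyl malonate and an alk-3-en-2-one, and the enone C=C is cut to a β-ketal aldehyde derived from ethyl 3-oxooctanoate.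
- Forward: ketalization, partial reduction and Wittig olefination give the enone. A Michael–Claisen annulation closes the only carbocycle, and bromination–dehydrobromination aromatizes it to a single benzyl resorcylate.
- That resorcylate is used directly as the ring A phenol and, after O-benzylation and saponification, as the ring B acid. The halves are joined at O4 with a carbodiimide, the ketals are hydrolysed and all benzyl groups are removed by hydrogenolysis.
- The target has no stereocentre. The E-alkene from the stabilized ylide is consumed in the annulation and the two sp3 ring centres of the dione vanish on aromatization.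

Key step: step 4

Assumption: the cyclohexanedione compounds 8–11 are handled as racemic mixtures of diastereomers and enol tautomers, since all their sp3 ring centres disappear on aromatization.

Step 1
Reactants: 1 ethyl 3-oxooctanoate; 2 ethylene glycol
Product: 3 ethyl 2-(2-pentyl-1,3-dioxolan-2-yl)acetate
Conditions: ethylene glycol (3 equiv), TsOH·H2O (cat.), toluene, reflux, Dean–Stark
Reagents that add atoms: ethylene glycol (2), OCCO
Why: Acid-catalysed ketalization with azeotropic removal of water should convert the ketone, which is far more electrophilic than the ester, into the dioxolane, as is routine for β-keto esters.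

Step 2
Reactants: 3 ethyl 2-(2-pentyl-1,3-dioxolan-2-yl)acetate
Product: 4 2-(2-pentyl-1,3-dioxolan-2-yl)acetaldehyde
Conditions: i-Bu2AlH (1.05 equiv), CH2Cl2, −78 °C; MeOH, then aq. KNaC4H4O6; used crude
Reagents that add atoms: none
Why: Partial ester reduction with i-Bu2AlH at low temperature should stop at the aldehyde, because the tetrahedral aluminium hemiacetal is held by chelation to a dioxolane oxygen and collapses only on work-up.

Step 3
Reactants: 4 2-(2-pentyl-1,3-dioxolan-2-yl)acetaldehyde; 5 1-(triphenylphosphoranylidene)propan-2-one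
Product: 6 (E)-5-(2-pentyl-1,3-dioxolan-2-yl)pent-3-en-2-one
Conditions: 5 (1.3 equiv), CH2Cl2, rt to 40 °C
Reagents that add atoms: 1-(triphenylphosphoranylidene)propan-2-one (5), CC(=O)C=P(c1ccccc1)(c1ccccc1)c1ccccc1
Why: Wittig olefination with a stabilized acyl ylide should give the E-enone under neutral conditions that are too weakly basic to enolize or β-eliminate the β-alkoxy aldehyde.

Step 4
Reactants: 6 (E)-5-(2-pentyl-1,3-dioxolan-2-yl)pent-3-en-2-one; 7 dibenzyl malonate
Product: 9 benzyl 2,4-dioxo-6-[(2-pentyl-1,3-dioxolan-2-yl)methyl]cyclohexane-1-carboxylate, via Michael adduct 8 (not isolated)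
Conditions: 7 (1.2 equiv), NaH (1.1 equiv), BnOH (0.1 equiv), THF, 0 °C; slow addition of 6 at 0 °C, then reflux; cold 0.5 M HCl to pH 4
Reagents that add atoms: dibenzyl malonate (7), O=C(CC(=O)OCc1ccccc1)OCc1ccccc1
Why: Sodium dibenzyl malonate adds in Michael fashion to the β-carbon of enone 6 (bond C1–C6) to give keto diester 8, and after proton exchange the methyl-ketone enolate attacks one benzyl ester in an intramolecular Claisen condensation (bond C2–C3) with loss of benzyloxide. The closest known reaction type is the Michael–Claisen (Michael–Dieckmann) annulation of malonates with alk-3-en-2-ones, which gives 6-alkyl dihydroresorcylates. The single ring closes in a 6-exo-trig mode through the CH3-derived enolate carbon, since closure from the internal CH2 would give a strained four-membered ring. The two new sp3 centres C1 and C6 are not controlled and need not be, because both become aromatic carbons in step 5. Chemoselectivity is required and is secured in three ways: deprotonation of the acidic cyclic 1,3-dione by the released benzyloxide pulls every reversible step forward; pre-forming the soft malonate anion and adding the enone slowly at 0 °C keeps free alkoxide low, so conjugate addition should outpace γ-deprotonation and vinylogous β-elimination of a dioxolane oxygen; and the all-benzyl ester set excludes ester scrambling while the dioxolane keeps the side-chain ketone out of the condensation.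

Step 5
Reactants: 9 benzyl 2,4-dioxo-6-[(2-pentyl-1,3-dioxolan-2-yl)methyl]cyclohexane-1-carboxylate
Product: 12 benzyl 2,4-dihydroxy-6-[(2-pentyl-1,3-dioxolan-2-yl)methyl]benzoate, via 3-bromo dione 10 (not isolated), via 5-bromo dione 11 (not isolated)
Conditions: NaOAc (1.0 equiv), Br2 (1.0 equiv), anhydrous DMF, 0 °C, then 80 °C; poured into cold aq. NaHCO3
Reagents that add atoms: none
Why: The dione enolate should be brominated at C3, the bromine should move to C5 by the HBr-mediated halogen transfer known for 2-bromocyclohexane-1,3-diones, and loss of HBr across C5–C6 with enolization should give the arene, which is the established bromination–dehydrobromination aromatization of 6-alkyl dihydroresorcylates; one equivalent of Br2 avoids nuclear bromination, and acetate, anhydrous DMF and the bicarbonate quench should keep the dioxolane closed.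

Step 6
Reactants: 12 benzyl 2,4-dihydroxy-6-[(2-pentyl-1,3-dioxolan-2-yl)methyl]benzoate (about half of the material); 13 benzyl bromide
Product: 14 benzyl 2,4-bis(benzyloxy)-6-[(2-pentyl-1,3-dioxolan-2-yl)methyl]benzoate
Conditions: BnBr (2.5 equiv), K2CO3 (3 equiv), DMF, 60 °C
Reagents that add atoms: benzyl bromide (13), BrCc1ccccc1
Why: Williamson etherification should benzylate both phenols, the hydrogen-bonded 2-OH needing the mild heating, while ester and ketal are inert to carbonate.

Step 7
Reactants: 14 benzyl 2,4-bis(benzyloxy)-6-[(2-pentyl-1,3-dioxolan-2-yl)methyl]benzoate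
Product: 15 2,4-bis(benzyloxy)-6-[(2-pentyl-1,3-dioxolan-2-yl)methyl]benzoic acid
Conditions: KOH (6 equiv), DMSO/H2O 4:1, 90 °C; then cold 1 M HCl to pH 4
Reagents that add atoms: potassium hydroxide, [K+].[OH-]
Why: Saponification with poorly solvated hydroxide in aqueous DMSO is the standard way to open di-ortho-substituted benzoates, and benzyl ethers and the dioxolane are stable to base and to the brief cold acidification.

Step 8
Reactants: 15 2,4-bis(benzyloxy)-6-[(2-pentyl-1,3-dioxolan-2-yl)methyl]benzoic acid; 12 benzyl 2,4-dihydroxy-6-[(2-pentyl-1,3-dioxolan-2-yl)methyl]benzoate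
Product: 16 benzyl 4-({2,4-bis(benzyloxy)-6-[(2-pentyl-1,3-dioxolan-2-yl)methyl]benzoyl}oxy)-2-hydroxy-6-[(2-pentyl-1,3-dioxolan-2-yl)methyl]benzoate
Conditions: 12 (1.1 equiv), DCC (1.2 equiv), DMAP (0.2 equiv), CH2Cl2, 0 °C to rt
Reagents that add atoms: none
Why: Steglich esterification should acylate only the 4-OH, because the 2-OH is tied up in a hydrogen bond to the neighbouring ester carbonyl and is flanked by it, and the dioxolanes prevent a side-chain enol from trapping the activated carboxyl as an isocoumarin.

Step 9
Reactants: 16 benzyl 4-({2,4-bis(benzyloxy)-6-[(2-pentyl-1,3-dioxolan-2-yl)methyl]benzoyl}oxy)-2-hydroxy-6-[(2-pentyl-1,3-dioxolan-2-yl)methyl]benzoate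
Product: 17 benzyl 4-{[2,4-bis(benzyloxy)-6-(2-oxoheptyl)benzoyl]oxy}-2-hydroxy-6-(2-oxoheptyl)benzoate
Conditions: PPTS (0.3 equiv), acetone/H2O 9:1, 50 °C
Reagents that add atoms: water, O
Why: Mild acid-catalysed ketal hydrolysis should free both ketones while the carboxyl is still a benzyl ester, so that enol lactonization to an isocoumarin is slow and the hindered depside ester is not attacked.

Step 10
Reactants: 17 benzyl 4-{[2,4-bis(benzyloxy)-6-(2-oxoheptyl)benzoyl]oxy}-2-hydroxy-6-(2-oxoheptyl)benzoate
Product: 18 4-{[2,4-dihydroxy-6-(2-oxoheptyl)benzoyl]oxy}-2-hydroxy-6-(2-oxoheptyl)benzoic acid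
Conditions: H2 (1 atm), 10% Pd/C, EtOAc, rt
Reagents that add atoms: none
Why: Catalytic hydrogenolysis should cleave the two benzyl ethers and the benzyl ester under neutral conditions that leave the aliphatic ketones and the depside ester untouched and give no acid or base to trigger lactonization.

**Compound list**
1 | ethyl 3-oxooctanoate | CCCCCC(=O)CC(=O)OCC | starting material
2 | ethylene glycol | OCCO | starting material
3 | ethyl 2-(2-pentyl-1,3-dioxolan-2-yl)acetate | CCCCCC1(CC(=O)OCC)OCCO1 | intermediate
4 | 2-(2-pentyl-1,3-dioxolan-2-yl)acetaldehyde | CCCCCC1(CC=O)OCCO1 | intermediate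
5 | 1-(triphenylphosphoranylidene)propan-2-one | CC(=O)C=P(c1ccccc1)(c1ccccc1)c1ccccc1 | starting material
6 | (E)-5-(2-pentyl-1,3-dioxolan-2-yl)pent-3-en-2-one | CC(=O)/C=C/CC1(CCCCC)OCCO1 | intermediate
7 | dibenzyl malonate | O=C(CC(=O)OCc1ccccc1)OCc1ccccc1 | starting material
8 | dibenzyl 2-[4-oxo-1-(2-pentyl-1,3-dioxolan-2-yl)pentan-2-yl]propanedioate (racemic, not isolated) | CCCCCC1(CC(CC(C)=O)C(C(=O)OCc2ccccc2)C(=O)OCc2ccccc2)OCCO1 | intermediate
9 | benzyl 2,4-dioxo-6-[(2-pentyl-1,3-dioxolan-2-yl)methyl]cyclohexane-1-carboxylate (racemic, diastereomer and enol mixture) | CCCCCC1(CC2CC(=O)CC(=O)C2C(=O)OCc2ccccc2)OCCO1 | intermediate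
10 | benzyl 3-bromo-2,4-dioxo-6-[(2-pentyl-1,3-dioxolan-2-yl)methyl]cyclohexane-1-carboxylate (not isolated) | CCCCCC1(CC2CC(=O)C(Br)C(=O)C2C(=O)OCc2ccccc2)OCCO1 | intermediate
11 | benzyl 5-bromo-2,4-dioxo-6-[(2-pentyl-1,3-dioxolan-2-yl)methyl]cyclohexane-1-carboxylate (not isolated) | CCCCCC1(CC2C(Br)C(=O)CC(=O)C2C(=O)OCc2ccccc2)OCCO1 | intermediate
12 | benzyl 2,4-dihydroxy-6-[(2-pentyl-1,3-dioxolan-2-yl)methyl]benzoate | CCCCCC1(Cc2cc(O)cc(O)c2C(=O)OCc2ccccc2)OCCO1 | intermediate
13 | benzyl bromide | BrCc1ccccc1 | starting material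
14 | benzyl 2,4-bis(benzyloxy)-6-[(2-pentyl-1,3-dioxolan-2-yl)methyl]benzoate | CCCCCC1(Cc2cc(OCc3ccccc3)cc(OCc3ccccc3)c2C(=O)OCc2ccccc2)OCCO1 | intermediate
15 | 2,4-bis(benzyloxy)-6-[(2-pentyl-1,3-dioxolan-2-yl)methyl]benzoic acid | CCCCCC1(Cc2cc(OCc3ccccc3)cc(OCc3ccccc3)c2C(=O)O)OCCO1 | intermediate
16 | benzyl 4-({2,4-bis(benzyloxy)-6-[(2-pentyl-1,3-dioxolan-2-yl)methyl]benzoyl}oxy)-2-hydroxy-6-[(2-pentyl-1,3-dioxolan-2-yl)methyl]benzoate | CCCCCC1(Cc2cc(OC(=O)c3c(OCc4ccccc4)cc(OCc4ccccc4)cc3CC3(CCCCC)OCCO3)cc(O)c2C(=O)OCc2ccccc2)OCCO1 | intermediate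
17 | benzyl 4-{[2,4-bis(benzyloxy)-6-(2-oxoheptyl)benzoyl]oxy}-2-hydroxy-6-(2-oxoheptyl)benzoate | CCCCCC(=O)Cc1cc(OC(=O)c2c(OCc3ccccc3)cc(OCc3ccccc3)cc2CC(=O)CCCCC)cc(O)c1C(=O)OCc1ccccc1 | intermediate
18 | 4-{[2,4-dihydroxy-6-(2-oxoheptyl)benzoyl]oxy}-2-hydroxy-6-(2-oxoheptyl)benzoic acid | CCCCCC(=O)Cc1cc(OC(=O)c2c(O)cc(O)cc2CC(=O)CCCCC)cc(O)c1C(=O)O | target

**Step count**
Total: 10 steps. Longest linear sequence: 10 steps (1 → 3 → 4 → 6 → 9 → 12 → 14 → 15 → 16 → 17 → 18), with 12 re-entering at step 8 as the second coupling partner.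

**Steps most likely to fail**

1. Step 5 (aromatization). The HBr set free at 80 °C may open the dioxolane, after which the side chain can lactonize onto the ester. The electron-rich arene may also be brominated further, and bromide may dealkylate the benzyl ester with subsequent decarboxylation. Fallback, from 9 back to 12, without acid: double deprotonation of 9 with LiN(i-Pr)2 (2.2 equiv) in THF at −78 °C and trapping of the dianion at C1 with PhSeBr should give benzyl 2,4-dioxo-1-(phenylselanyl)-6-[(2-pentyl-1,3-dioxolan-2-yl)methyl]cyclohexane-1-carboxylate F1. Oxidation with H2O2 and pyridine in CH2Cl2 at 0 °C should give the selenoxide, benzyl 2,4-dioxo-1-(phenylseleninyl)-6-[(2-pentyl-1,3-dioxolan-2-yl)methyl]cyclohexane-1-carboxylate F2, which should undergo syn-elimination across C1–C6 in the flask and enolize to 12.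

2. Step 4 (annulation). γ-Deprotonation of the enone may compete with conjugate addition and lead to vinylogous β-elimination that opens the dioxolane, and the Michael addition may revert or the enone oligomerize before ring closure. Fallback, from 4 back to 9, with the roles of the partners exchanged so that the acceptor is a less acidic unsaturated ester: Wittig olefination of 4 with benzyl (triphenylphosphoranylidene)acetate in CH2Cl2 should give benzyl (E)-4-(2-pentyl-1,3-dioxolan-2-yl)but-2-enoate F3. Treatment of F3 with benzyl acetoacetate and NaH with catalytic BnOH in THF at reflux should give, by Michael addition, dibenzyl 2-acetyl-3-[(2-pentyl-1,3-dioxolan-2-yl)methyl]pentanedioate F4, which is not isolated. Claisen closure of its acetyl methyl onto the chain ester then gives 9.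

3. Step 8 (depside esterification). Activation of the di-ortho-substituted acid may be slow, so the O-acylisourea can rearrange to an N-acylurea, and some acylation at O2 or at both phenols may occur. Fallback, from 15 back to 16, through a pre-formed acyl halide made under neutral conditions: 15 with 1-chloro-N,N,2-trimethylprop-1-en-1-amine in CH2Cl2 at 0 °C should give 2,4-bis(benzyloxy)-6-[(2-pentyl-1,3-dioxolan-2-yl)methyl]benzoyl chloride F5. F5 is then added to 12 with Et3N and catalytic DMAP in CH2Cl2 at 0 °C to give 16.

**Further compounds**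
F1 | step 5 | benzyl 2,4-dioxo-1-(phenylselanyl)-6-[(2-pentyl-1,3-dioxolan-2-yl)methyl]cyclohexane-1-carboxylate | CCCCCC1(CC2CC(=O)CC(=O)C2([Se]c2ccccc2)C(=O)OCc2ccccc2)OCCO1
F2 | step 5 | benzyl 2,4-dioxo-1-(phenylseleninyl)-6-[(2-pentyl-1,3-dioxolan-2-yl)methyl]cyclohexane-1-carboxylate | CCCCCC1(CC2CC(=O)CC(=O)C2([Se](=O)c2ccccc2)C(=O)OCc2ccccc2)OCCO1
F3 | step 4 | benzyl (E)-4-(2-pentyl-1,3-dioxolan-2-yl)but-2-enoate | CCCCCC1(C/C=C/C(=O)OCc2ccccc2)OCCO1
F4 | step 4 | dibenzyl 2-acetyl-3-[(2-pentyl-1,3-dioxolan-2-yl)methyl]pentanedioate | CCCCCC1(CC(CC(=O)OCc2ccccc2)C(C(C)=O)C(=O)OCc2ccccc2)OCCO1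
F5 | step 8 | 2,4-bis(benzyloxy)-6-[(2-pentyl-1,3-dioxolan-2-yl)methyl]benzoyl chloride | CCCCCC1(Cc2cc(OCc3ccccc3)cc(OCc3ccccc3)c2C(Cl)=O)OCCO1
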